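The route rests on disconnecting the bond between C1' of the side chain and C5 of the benzene ring, the carbon meta to both oxygen-bearing carbons C1 and C3, which electrophilic substitution cannot address. 1-Bromoicosane (1) and dichloride 2 give, through Grignard reagent 3, allylic chloride 4, whose methylidene masks the C2' ketone. Dissolving-metal reduction turns the carboxyl-bearing ring carbon of 3,5-dimethoxybenzoic acid (5) into the nucleophilic centre of dienediolate 6, which is alkylated by 4 in the same flask to give, through salt 7, quaternary dienyl acid 8. The carboxyl group is then expelled as CO2 on rearomatisation; alkene cleavage and ether removal finish the route.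

Key step: step 2

Assumption: in liquid ammonia acid 5 is present as its ammonium salt, and that ammonium proton is taken as the one delivered to ring carbon C4, so the reduction is balanced with two lithium atoms per molecule of 5 (in practice a slight excess is titrated in). The target has no stereocentre.

Step 1
Reactants: 1 1-bromoicosane; 2 3-chloro-2-(chloromethyl)prop-1-ene
Product: 4 2-(chloromethyl)tricos-1-ene, via icosylmagnesium bromide 3 (not isolated)
Conditions: Mg turnings, THF, 45 °C; then slow addition to 2 (3 equiv), CuI (5 mol %), THF, −20 → 0 °C; excess 2 removed by distillation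
Reagents that add atoms: none
Why: Grignard formation followed by copper-catalysed allylic substitution on a symmetrical bis-allylic dichloride, for which the SN2 and SN2' pathways give the same product, while inverse addition to a threefold excess of 2 should hold back the second displacement.

Step 2
Reactants: 5 3,5-dimethoxybenzoic acid; 4 2-(chloromethyl)tricos-1-ene
Product: 8 3,5-dimethoxy-1-(2-methylidenetricosyl)cyclohexa-2,5-diene-1-carboxylic acid, via dilithium dienediolate 6 (not isolated), via lithium carboxylate 7 (not isolated)
Conditions: Li (ca. 2.2 equiv, to a faint persistent blue), NH3(l)/THF, −78 °C; a drop of isoprene to discharge the colour; 4 in THF, −78 → −33 °C; NH3 evaporated; cold aq. HCl to pH 4–5, Et2O, 0 °C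
Reagents that add atoms: none
Why: Birch reductive alkylation, in which two electrons from Li enter the carboxylate-bearing ring, protonation occurs at C4 (para to the carboxylate and ortho to both methoxy groups), and the remaining charge rests in dienediolate 6 centred on the ipso carbon, with both methoxy groups left on the two surviving enol ether double bonds. This carbon nucleophile displaces chloride from 4 (SN2, the SN2' path giving the identical product) and creates the quaternary carbon that becomes ring carbon C5 bonded to C1'; the closest known reaction type is the reductive alkylation of benzoic acids with alkyl and allyl halides. No ring is closed and no stereocentre arises, because the two ring arms at the quaternary carbon are identical. The selectivity needed is regiochemical, and it is secured because the carboxylate (1,4-reduction across ipso and para carbons) and the two methoxy groups (which stay on double bonds) direct the reduction the same way and confine the carbanion to the ipso carbon. The unhindered allylic CH2Cl terminus offsets the steric demand of the tertiary nucleophile, and discharging surplus Li beforehand protects the chloride, while the isolated 1,1-disubstituted alkene is not reduced by dissolving metal. Brief acidification at 0 °C to pH 4–5 should free the acid from salt 7 without hydrolysing the enol ethers.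

Step 3
Reactants: 8 3,5-dimethoxy-1-(2-methylidenetricosyl)cyclohexa-2,5-diene-1-carboxylic acid
Product: 9 1,3-dimethoxy-5-(2-methylidenetricosyl)benzene
Conditions: Pb(OAc)4 (1.1 equiv), pyridine (2 equiv), C6H6, rt
Reagents that add atoms: none
Why: Oxidative decarboxylation by tetravalent lead, in which the lead carboxylate loses CO2 to a methoxy-stabilised cyclohexadienyl radical that is oxidised to the arenium ion and sheds the C4 proton, so that aromatisation should drive the reaction at room temperature, where the isolated alkene is expected to survive.

Step 4
Reactants: 9 1,3-dimethoxy-5-(2-methylidenetricosyl)benzene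
Product: 11 1-(3,5-dimethoxyphenyl)tricosan-2-one, via vicinal diol 10 (not isolated)
Conditions: OsO4 (2 mol %), NaIO4 (4 equiv), 2,6-lutidine (2 equiv), dioxane/THF/H2O, rt
Reagents that add atoms: osmium tetroxide OsO4, O=[Os](=O)(=O)=O (delivers the carbonyl oxygen); sodium periodate NaIO4, [Na+].[O-]I(=O)(=O)=O (terminal oxidant that restores it)
Why: Lemieux–Johnson oxidation, in which OsO4 dihydroxylates the unhindered 1,1-disubstituted alkene to racemic diol 10 and NaIO4 cleaves it at once to the ketone and formaldehyde, the dimethoxyarene being inert to both oxidants and 2,6-lutidine suppressing over-oxidation.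

Step 5
Reactants: 11 1-(3,5-dimethoxyphenyl)tricosan-2-one
Product: 13 5-(2-oxotricosyl)benzene-1,3-diol, via aryl dibromoborate 12 (not isolated)
Conditions: BBr3 (3.5 equiv), CH2Cl2, −78 °C → rt; then H2O, 0 °C
Reagents that add atoms: none
Why: Lewis-acid cleavage of aryl methyl ethers, in which BBr3 binds each methoxy oxygen and bromide removes the methyl group by SN2 to give borate 12, which water hydrolyses to the resorcinol, while the ketone only ties up one further equivalent of BBr3 and is released on work-up.

Compound list
1 | 1-bromoicosane | CCCCCCCCCCCCCCCCCCCCBr | starting material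
2 | 3-chloro-2-(chloromethyl)prop-1-ene | C=C(CCl)CCl | starting material
3 | icosylmagnesium bromide | CCCCCCCCCCCCCCCCCCCC[Mg]Br | intermediate (not isolated)
4 | 2-(chloromethyl)tricos-1-ene | C=C(CCl)CCCCCCCCCCCCCCCCCCCCC | intermediate
5 | 3,5-dimethoxybenzoic acid | COc1cc(cc(OC)c1)C(=O)O | starting material
6 | dilithium (3,5-dimethoxycyclohexa-2,5-dien-1-ylidene)methanediolate | [Li+].[Li+].[O-]C([O-])=C1C=C(OC)CC(OC)=C1 | intermediate (not isolated)
7 | lithium 3,5-dimethoxy-1-(2-methylidenetricosyl)cyclohexa-2,5-diene-1-carboxylate | [Li+].[O-]C(=O)C1(CC(=C)CCCCCCCCCCCCCCCCCCCCC)C=C(OC)CC(OC)=C1 | intermediate (not isolated)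
8 | 3,5-dimethoxy-1-(2-methylidenetricosyl)cyclohexa-2,5-diene-1-carboxylic acid | C=C(CC1(C(=O)O)C=C(OC)CC(OC)=C1)CCCCCCCCCCCCCCCCCCCCC | intermediate
9 | 1,3-dimethoxy-5-(2-methylidenetricosyl)benzene | C=C(Cc1cc(OC)cc(OC)c1)CCCCCCCCCCCCCCCCCCCCC | intermediate
10 | 2-[(3,5-dimethoxyphenyl)methyl]tricosane-1,2-diol (racemic) | OCC(O)(Cc1cc(OC)cc(OC)c1)CCCCCCCCCCCCCCCCCCCCC | intermediate (not isolated)
11 | 1-(3,5-dimethoxyphenyl)tricosan-2-one | CCCCCCCCCCCCCCCCCCCCCC(=O)Cc1cc(OC)cc(OC)c1 | intermediate
12 | 1-[3,5-bis(dibromoboranyloxy)phenyl]tricosan-2-one | CCCCCCCCCCCCCCCCCCCCCC(=O)Cc1cc(OB(Br)Br)cc(OB(Br)Br)c1 | intermediate (not isolated)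
13 | 5-(2-oxotricosyl)benzene-1,3-diol (5-(2'-oxotricosyl)resorcinol) | CCCCCCCCCCCCCCCCCCCCCC(=O)Cc1cc(O)cc(O)c1 | target

Total step count: 5. Longest linear sequence: 5 steps (1 → 4 → 8 → 9 → 11 → 13).

Steps most likely to fail

Step 2. The C-alkylation of the hindered dienediolate may stay incomplete because the waxy C24 chloride comes out of solution in cold ammonia/THF. The chloride may also be consumed by residual solvated electrons or amide, and the enol ethers may hydrolyse during acidification. The fallback sets out from 5 and keeps the reductive alkylation but uses a small, soluble electrophile and attaches the chain afterwards. Dianion 6 would be generated as before and treated with a large excess of dichloride 2, which should give lithium 1-[2-(chloromethyl)prop-2-en-1-yl]-3,5-dimethoxycyclohexa-2,5-diene-1-carboxylate F1. The same cold acidification should give 1-[2-(chloromethyl)prop-2-en-1-yl]-3,5-dimethoxycyclohexa-2,5-diene-1-carboxylic acid F2. Pb(OAc)4 in benzene with pyridine should then aromatise this acid with loss of CO2 to 1-[2-(chloromethyl)prop-2-en-1-yl]-3,5-dimethoxybenzene F3. CuI-catalysed coupling of this allylic chloride with Grignard reagent 3 in THF (SN2 and SN2' again converge) comes back to the route at 9.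

Step 3. The acetic acid set free may hydrolyse the enol ethers before the lead carboxylate fragments, and the oxidant may acetoxylate the alkene or the electron-rich ring. The fallback sets out from 4 and forms the same C5–C1' bond with reversed polarity, so that no dearomatised acid is involved. Purchased 1-bromo-3,5-dimethoxybenzene F4 would be converted with Mg in THF into (3,5-dimethoxyphenyl)magnesium bromide F5. This aryl Grignard reagent would be coupled with allylic chloride 4 under CuI catalysis at 0 °C, a known aryl–allyl substitution, and the fallback comes back to the route at 9.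

Step 1. A second displacement on the product allylic chloride and Wurtz-type homocoupling of the long-chain Grignard reagent may give waxy hydrocarbons that are hard to separate. The fallback sets out from Grignard reagent 3 and uses an electrophile whose product is no longer an allylic halide. CuI-catalysed SN2' addition of 3 to purchased ethyl 2-(bromomethyl)prop-2-enoate F6 in THF at −78 °C should give ethyl 2-methylidenetricosanoate F7. Reduction with i-Bu2AlH in CH2Cl2 at −78 °C should give 2-methylidenetricosan-1-ol F8. An Appel chlorination (PPh3, CCl4) of this allylic alcohol comes back to the route at 4.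

Further compounds
F1 | step 2 | lithium 1-[2-(chloromethyl)prop-2-en-1-yl]-3,5-dimethoxycyclohexa-2,5-diene-1-carboxylate | [Li+].[O-]C(=O)C1(CC(=C)CCl)C=C(OC)CC(OC)=C1
F2 | step 2 | 1-[2-(chloromethyl)prop-2-en-1-yl]-3,5-dimethoxycyclohexa-2,5-diene-1-carboxylic acid | OC(=O)C1(CC(=C)CCl)C=C(OC)CC(OC)=C1
F3 | step 2 | 1-[2-(chloromethyl)prop-2-en-1-yl]-3,5-dimethoxybenzene | C=C(CCl)Cc1cc(OC)cc(OC)c1
F4 | step 3 | 1-bromo-3,5-dimethoxybenzene (purchased) | COc1cc(Br)cc(OC)c1
F5 | step 3 | (3,5-dimethoxyphenyl)magnesium bromide | COc1cc([Mg]Br)cc(OC)c1
F6 | step 1 | ethyl 2-(bromomethyl)prop-2-enoate (purchased) | C=C(CBr)C(=O)OCC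
F7 | step 1 | ethyl 2-methylidenetricosanoate | C=C(C(=O)OCC)CCCCCCCCCCCCCCCCCCCCC
F8 | step 1 | 2-methylidenetricosan-1-ol | C=C(CO)CCCCCCCCCCCCCCCCCCCCC
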